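# Proposed total synthesis of shimalactone B

## Analysis of the target

Shimalactone B (42) is made of two bicyclic halves joined by an E-trisubstituted alkene; its carbons are numbered here C1–C21 along the chain, with C1–C4 the butenyl carbinol, C5, C6, C11 and C12 the cyclobutane, C7–C10 the ring diene, C13=C14 the linker, C15–C20 the oxabicycle and C21 the methyl group on C20. The left half is a cis-fused bicyclo[4.2.0]octa-2,4-diene with two quaternary cyclobutane carbons, C5 and C11. On the four-membered ring the C5 methyl group, the fusion bonds to C7 and C10, and C13 lie on one face (α), whereas the C4 branch, H6, the C11 methyl group and H12 lie on the other (β), and the exocyclic carbinol C4 is R. The right half is a 2-oxabicyclo[2.2.1]heptane-3,5-dione with quaternary C15 (the one-carbon bridge) and quaternary C18 (the bridgehead between the two carbonyl groups), with C16 S, C20 R, the C20 methyl group endo, the C15 methyl group over the lactone bridge and the alkenyl chain over the ketone bridge. Sensitive groups are the conjugated diene in the strained bicycle (acid, thermal six-electron ring opening), the non-enolisable β-keto lactone (retro-Claisen cleavage by nucleophiles, β-elimination of the lactone oxygen through a C20 enolate), the allylic C4 alcohol and the epimerisable C20. The difficulty lies in the four quaternary carbons and in the C13=C14 bond, which sits between the hindered carbons C12 and C15, so that a late olefination there is unattractive. The plan rests on one feature of the four-membered ring: C6 (H) and C11 (CH3) are cis and both adjoin C12. With C12 as a ketone, the C6=C11 bond is therefore the alkene of a strained cyclobutenone whose two faces differ only through quaternary C5, and a diene can be annulated onto it.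

## Retrosynthetic reasoning

**42 from 41.** Only the C4–O silyl bond is cut. The silyl ether protects the allylic alcohol through the oxidation, organometallic and acid steps and can be removed without base, which the β-keto lactone would not tolerate.

**41 from 40 (C15–C18).** This bond joins two quaternary carbons. Cutting it leaves a tertiary allylic alcohol at C15 and a β-keto-δ-lactone whose enol carbon C18 sits across the ring from C16. Forward, ionisation to the C13–C15 allyl cation and capture by C18 forms the bond, both quaternary centres and the oxabicycle in one operation. The cut is made here and not at C13=C14 because an olefination between C12 and C15 would be between two neopentyl-type carbons. The forward reaction has to ionise the alcohol without touching the ring diene, close at C15, and do so on the correct face.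

**40 from 26 and 36 (C14–C15).** An E-alkenyl metal from 26 adds to the methyl ketone of 36. The two halves are of similar size, so the route becomes convergent. The alkene geometry must be retained and the addition must spare the β-keto lactone.

**36 from 35, 33, 30 and 31; 30 from 27 and 28.** The lactone C–O bond comes from acyl transfer within 35. The C16–C20 bond comes from an anti aldol of β-ketoimide 30 with methacrolein 31, and the C15 ketone from cleavage of the alkene of 33. The aldol sets C16 and C20; C18 need not be controlled because it is enolised later.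

**26 from 24 and 23.** The C13 methyl and the C14 iodide are both introduced by carbometalation of terminal alkyne 24, which fixes the E geometry. The alkyne comes from aldehyde 23. The aldehyde is chosen because it makes C12 epimerisable, so this centre can be set thermodynamically.

**23 from 21, 19, 18 and 15.** C13 is attached to the C12 ketone of 15 by methylenation, followed by hydroboration and oxidation. The ring diene is unveiled from 18 by cutting C10–O and C7–H in a 1,4-elimination. It is unveiled before the aldehyde stage so that C10 is already planar when C12 is equilibrated.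

**15 from 12 and 14 (C6–C7 and C10–C11).** This is the central disconnection: a Diels–Alder reaction of cyclobutenone 12 with silyloxydiene 14. It builds the six-membered ring, the cis fusion and quaternary C11 at once. The oxygen on C10 steers the regiochemistry and later serves as the leaving group.

**12 from 11, 8 and 9.** The cyclobutane bonds C5–C6 and C11–C12 come from a [2+2] cycloaddition of the ketene derived from acid chloride 8 with enol ether 9, followed by β-elimination of the ethoxy group of 11. Enol ether 9 is chosen over an acetylenic ketenophile with later carbonyl transposition. With 9 the ketene carbon remains the ring carbonyl C12, and the expected facial preference of the ketene then gives the required C4/C5 relationship. Transposition would exchange the roles of C6 and C12 and invert that relationship.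

**8 from 7, 5, 4, 1 and 2; 14 from 13.** C4 is set by an auxiliary-controlled aldol of imide 1 with tiglaldehyde 2. The α-centre of the aldol is lost in the ketene. Diene 14 is the silyl dienol ether of enal 13.

## Alternatives that were turned down

**Alternative 1:** The cyclobutane bonds C5–C6 and C11–C12 are cut, which leads back to an arene and an alkene. Forward, irradiation of dimethyl mesaconate A1 dissolved in mesitylene A2 would give diester A3 by ortho photocycloaddition, with the C7=C8–C9=C10 diene already in place.
- For: all carbons C5–C12 and three methyl groups arrive in one step from the bulk chemicals A1 and A2. No oxygen has to be removed from C10. The C12 ester of A3 is epimerisable.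
- Against: two orientations of A1 on the reacting bond of arene A2 are possible. Meta cycloaddition and secondary photoreactions of the diene compete. A1 can isomerise under irradiation, which would scramble C5 against C12. A3 would be racemic. The C5 ester would still have to become the C4 carbinol next to a quaternary centre, under substrate control of uncertain sense.
- Comparison: this route is clearly shorter to the core and better in atom economy. The chosen route is longer but fixes C4 first with an auxiliary and passes that information to C5 and then to C6 and C11 by steric control, so the absolute configuration is addressed from the start.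

**Alternative 2:** The C16–C20 bond of the oxabicycle is cut. Forward, Rh2(OAc)4 would decompose diazo ketone A4, and the carbenoid would insert into the cis C16–H bond of its lactone ring to give oxabicycle ester A5.
- For: insertion proceeds with retention at C16, and the oxabicycle is made in isolation, away from the acid-sensitive diene. On that point it is stronger than the chosen route.
- Against: the C–H bond is next to an acyloxy oxygen and therefore deactivated. The closure is bridged across the lactone. A carbenoid bearing a methyl group can collapse by a 1,2-hydride shift instead of inserting. Both quaternary centres must already be present in A4. A5 also carries C14 as a carboxyl carbon, so a trisubstituted alkene would have to be formed by olefination at a neopentyl position.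
- Comparison: the chosen route forms C15–C18 on the complete skeleton and so never needs that olefination.

**Alternative 3:** The C16–C17 and C15–C18 bonds are cut. Forward, ketene A6 would add across its Z-trisubstituted alkene in a crossed [2+2] to give bicyclo[2.1.1]hexanone A7, and a Baeyer–Villiger oxidation would then insert oxygen between C16 and C17.
- For: both quaternary centres C15 and C18 and two rings form in one thermal step from an acyclic precursor with a single stereocentre.
- Against: the crossed mode competes with the parallel one. In A7 the ketone is flanked by quaternary C18 and tertiary C16, so the usual migratory preference would insert oxygen on the C18 side, which is the wrong regiochemistry. Ketal removal and the same C13=C14 linking problem remain.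
- Comparison: it is stronger in the number of bonds formed per step. The chosen route forms the lactone C–O bond by an aldol and acyl transfer, where no regiochemical question arises.

Key step: step 8

## Route

Assumption: ethyl prop-1-enyl ether (9) is used as the commercial E/Z mixture; the two stereocentres it creates at C6 and C11 are removed in step 6.

Assumption: adduct 15 is drawn as the endo isomer; an exo isomer would differ only at C7 and C10, which become sp2 in step 12, and would converge on 19.

Step 1
Reactants: 1 (S)-4-benzyl-3-propionyloxazolidin-2-one; 2 tiglaldehyde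
Product: 4 (S)-4-benzyl-3-[(2S,3S,4E)-3-hydroxy-2,4-dimethylhex-4-enoyl]oxazolidin-2-one, via dibutylboron Z-enolate 3 (not isolated)
Conditions: Bu2BOTf, i-Pr2NEt, CH2Cl2, −78 → 0 °C; 2, −78 → 0 °C; H2O2, MeOH, pH 7 buffer
Reagents that add atoms: none
Why: Auxiliary-controlled syn aldol (Evans) through a chair transition state of the Z-boron enolate; the benzyl group of the auxiliary fixes the carbinol carbon (C4 of the target), and the α-centre is lost again in step 5.

Step 2
Reactants: 4 aldol adduct
Product: 5 (S)-4-benzyl-3-[(2S,3S,4E)-3-(tert-butyldimethylsilyloxy)-2,4-dimethylhex-4-enoyl]oxazolidin-2-one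
Conditions: TBSOTf, 2,6-lutidine, CH2Cl2, 0 °C
Reagents that add atoms: tert-butyldimethylsilyl triflate, CC(C)(C)[Si](C)(C)OS(=O)(=O)C(F)(F)F
Why: Silylation of the hindered secondary alcohol with the silyl triflate; the ether blocks retro-aldol cleavage and carries C4 through to the last step.

Step 3
Reactants: 5 silyl ether
Product: 7 (2S,3S,4E)-3-(tert-butyldimethylsilyloxy)-2,4-dimethylhex-4-enoic acid, via lithium peroxycarboxylate 6 (not isolated)
Conditions: LiOH, H2O2, THF/H2O, 0 °C; Na2SO3; aq. HCl to pH 3
Reagents that add atoms: lithium hydroperoxide (from LiOH and H2O2), [Li+].[O-]O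
Why: Hydroperoxide attacks the exocyclic imide carbonyl selectively and the auxiliary is released; sulfite reduces the peroxy acid to the acid.

Step 4
Reactants: 7 acid
Product: 8 (2S,3S,4E)-3-(tert-butyldimethylsilyloxy)-2,4-dimethylhex-4-enoyl chloride
Conditions: 1-chloro-N,N,2-trimethylprop-1-en-1-amine, CH2Cl2, 0 °C → rt
Reagents that add atoms: 1-chloro-N,N,2-trimethylprop-1-en-1-amine, CC(C)=C(Cl)N(C)C
Why: Neutral acid chloride formation with the Ghosez reagent, which liberates no HCl and so spares the silyl ether.

Step 5
Reactants: 8 acid chloride; 9 ethyl prop-1-enyl ether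
Product: 11 (2R)-3-ethoxy-2,4-dimethyl-2-[(1R,2E)-1-(tert-butyldimethylsilyloxy)-2-methylbut-2-en-1-yl]cyclobutan-1-one (mixture at C3 and C4 of the ring), via ketene 10 (not isolated)
Conditions: Et3N, 9 (5 equiv), MeCN, 60 °C, slow addition of 8
Reagents that add atoms: none
Why: Dehydrochlorination gives ketene 10; in a thermal ketene–enol ether [2+2] cycloaddition its carbonyl carbon (C12) is attacked by the β-carbon of the enol ether and its α-carbon (C5) closes onto the oxocarbenium carbon (C6). With the C4–O bond near the plane of the ketene substituents and the butenyl group anti to the incoming carbon, C6 should bond anti to the silyloxy group, which is the C4/C5 relationship of the target.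

Step 6
Reactants: 11 ethoxycyclobutanone
Product: 12 (4R)-4-[(1R,2E)-1-(tert-butyldimethylsilyloxy)-2-methylbut-2-en-1-yl]-2,4-dimethylcyclobut-2-en-1-one
Conditions: KN(SiMe3)2, THF, −78 → 0 °C; AcOH
Reagents that add atoms: none
Why: E1cB elimination: C11 is the only enolisable position, and its potassium enolate expels the β-ethoxide to give the conjugated cyclobutenone, while quaternary C5 is untouched. Low temperature and an acidic quench limit re-addition of ethoxide and thermal ring opening of 12.

Step 7
Reactants: 13 (E)-2-methylpent-2-enal
Product: 14 (1E,3E)-2-methyl-1-(triethylsilyloxy)penta-1,3-diene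
Conditions: TESOTf, Et3N, Et2O, 0 °C → rt
Reagents that add atoms: triethylsilyl triflate, CC[Si](CC)(CC)OS(=O)(=O)C(F)(F)F
Why: O-silylation of the enal and γ-deprotonation give the silyl dienol ether; the s-trans enal leads to the 1E geometry, the new C3=C4 bond forms E, and only the E,E isomer can adopt the s-cis conformation needed in step 8.

Step 8
Reactants: 12 cyclobutenone; 14 silyloxydiene
Product: 15 endo adduct 8-[(1R,2E)-1-(tert-butyldimethylsilyloxy)-2-methylbut-2-en-1-yl]-2,4,6,8-tetramethyl-5-(triethylsilyloxy)bicyclo[4.2.0]oct-3-en-7-one (target numbering: C12 ketone; C8=C9; H6 and C11 methyl β; C7 methyl and C10 silyloxy α)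
Conditions: 14 (3 equiv), ZnCl2 (0.3 equiv), CH2Cl2/Et2O, 0 °C → rt
Reagents that add atoms: none
Why: A concerted but asynchronous normal-demand [4+2] cycloaddition: the diene terminus remote from oxygen (C7, largest HOMO coefficient) bonds first to the enone β-carbon C6, and the oxygen-bearing terminus C10 bonds to the α-carbon C11. The closest known reaction type is the Diels–Alder reaction of cyclobutenones with 1-oxygenated dienes, in which strain release on pyramidalisation makes the four-membered enone far more reactive than larger cycloalkenones; ZnCl2 lowers the LUMO further. The six-membered ring C6–C11 is closed by suprafacial addition to both components, so the ring fusion is necessarily cis and quaternary C11 forms in the same event. C6 and C11 are controlled by C5: the diene should approach the planar cyclobutenone on the face of the C5 methyl, anti to the branched silyloxyalkenyl group next to C6. C7 and C10 follow from the E,E geometry of the diene (methyl and silyloxy cis) and the endo orientation of the carbonyl; both are erased in step 12, so endo/exo selectivity is not required. The regiochemistry needed (oxygenated carbon next to C11) relies on the silyloxy donor outweighing the two methyl groups of the diene. The temperature is kept at or below room temperature so that 12 does not open to a vinylketene.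

Step 9
Reactants: 15 ketone
Product: 16 C12-methylene compound (target numbering: C12=C13H2; otherwise as 15)
Conditions: Ph3PCH3Br, KOt-Bu, toluene, 0 → 60 °C
Reagents that add atoms: methyltriphenylphosphonium bromide (as its ylide), C[P+](c1ccccc1)(c1ccccc1)c1ccccc1.[Br-]
Why: Wittig methylenation; the cyclobutanone is non-enolisable (C5 and C11 quaternary) and strain-activated, so the hindered carbonyl should still accept the small ylide, and the β-silyloxy group cannot be eliminated.

Step 10
Reactants: 16 bis-silyl ether
Product: 17 C10 alcohol (C4 silyl ether retained)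
Conditions: HF·pyridine, pyridine, THF, 0 °C
Reagents that add atoms: none
Why: Buffered fluoride cleaves the triethylsilyl ether much faster than the tert-butyldimethylsilyl ether, which should remain on C4.

Step 11
Reactants: 17 allylic alcohol
Product: 18 C10 methyl carbonate
Conditions: ClCO2Me, pyridine, DMAP, CH2Cl2, 0 °C → rt
Reagents that add atoms: methyl chloroformate, COC(=O)Cl
Why: Acylation of the hindered allylic alcohol gives a leaving group for palladium; no base-sensitive group is present at this stage.

Step 12
Reactants: 18 allylic carbonate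
Product: 19 triene (target numbering: C7=C8–C9=C10 diene; C12=C13H2)
Conditions: Pd(PPh3)4 (10 mol%), THF, 60 °C
Reagents that add atoms: none
Why: Tsuji-type 1,4-elimination: zerovalent palladium ionises the allylic carbonate with inversion to the π-allyl complex over C8–C10, and syn β-hydride loss from C7 gives the diene without a free cation next to the cyclobutane. C7–H is trans to the C10 oxygen in every adduct of the E,E-diene and therefore on the palladium face; C11 carries no hydrogen, so the elimination is regiospecific.

Step 13
Reactants: 19 triene
Product: 21 C13 primary alcohol (C12 epimers), via B-alkyl-9-borabicyclononane 20 (not isolated)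
Conditions: 9-BBN, THF, 0 °C → rt; NaOH, H2O2, 0 °C
Reagents that add atoms: hydrogen peroxide, OO
Why: Hydroboration–oxidation; 9-BBN adds much faster to the 1,1-disubstituted exocyclic alkene, with boron on terminal C13, than to the trisubstituted alkenes of the diene and the side chain. The new C12–H centre is expected as a mixture and is corrected in step 14.

Step 14
Reactants: 21 primary alcohol
Product: 23 C13 aldehyde with C12 as in the target (formyl group α), via C12-epimeric aldehyde mixture 22 (not isolated)
Conditions: Dess–Martin periodinane, NaHCO3, CH2Cl2, 0 °C → rt; then DBU (0.2 equiv), CH2Cl2, rt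
Reagents that add atoms: none
Why: Dess–Martin oxidation, then base-mediated epimerisation through the enol. The α-formyl group meets only the C5 methyl and planar C10, whereas the β-formyl group meets the branched C4 substituent and the C11 methyl, so the equilibrium should favour the target configuration at C12.

Step 15
Reactants: 23 aldehyde
Product: 24 terminal alkyne (C13≡C14H)
Conditions: dimethyl (1-diazo-2-oxopropyl)phosphonate, K2CO3, MeOH, 0 °C → rt
Reagents that add atoms: dimethyl (1-diazo-2-oxopropyl)phosphonate, COP(=O)(OC)C(=[N+]=[N-])C(C)=O
Why: Seyferth–Gilbert homologation with the Ohira–Bestmann reagent; the carbonate/methanol medium keeps the α-centre in equilibrium, and after alkyne formation C12 is no longer epimerisable.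

Step 16
Reactants: 24 alkyne
Product: 26 (E)-alkenyl iodide (C13 methyl; C14 iodide), via alkenylalane 25 (not isolated)
Conditions: AlMe3, Cp2ZrCl2 (0.3 equiv), H2O (1 equiv), CH2Cl2, −25 °C; I2, THF, −30 °C
Reagents that add atoms: trimethylaluminium, C[Al](C)C; iodine, II
Why: Negishi zirconium-catalysed carboalumination adds methyl and aluminium syn across the terminal alkyne with aluminium on the terminal carbon; iodinolysis with retention gives the E-iodide.

Step 17
Reactants: 27 (R)-4-benzyl-3-propionyloxazolidin-2-one; 28 propionyl chloride
Product: 30 (R)-4-benzyl-3-[(2S)-2-methyl-3-oxopentanoyl]oxazolidin-2-one, via lithium Z-enolate 29 (not isolated)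
Conditions: LiN(i-Pr)2, THF, −78 °C; 28, −78 °C
Reagents that add atoms: none
Why: C-acylation of the chelated lithium Z-enolate on the face opposite the benzyl group; the β-ketoimide is configurationally stable at C2 because allylic strain disfavours its enolisation.

Step 18
Reactants: 30 β-ketoimide; 31 methacrolein
Product: 33 (R)-4-benzyl-3-[(2S,4R,5S)-5-hydroxy-2,4,6-trimethyl-3-oxohept-6-enoyl]oxazolidin-2-one, via dicyclohexylboron E-enolate 32 (not isolated)
Conditions: (c-C6H11)2BCl, Me2NEt, Et2O, 0 °C; 31, −78 °C; H2O2, MeOH, pH 7 buffer
Reagents that add atoms: none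
Why: Anti aldol of the E-boron enolate of the ethyl ketone through a chair transition state; the C2 methyl stereocentre directs the enolate face and should give the 2,4-anti-4,5-anti adduct, which sets C20 (R) and C16 (S) of the target.

Step 19
Reactants: 33 aldol adduct
Product: 35 (R)-4-benzyl-3-[(2S,4R,5S)-5-hydroxy-2,4-dimethyl-3,6-dioxoheptanoyl]oxazolidin-2-one, via ozonide 34 (not isolated)
Conditions: O3, CH2Cl2, −78 °C; Me2S, −78 °C → rt
Reagents that add atoms: ozone, [O-][O+]=O
Why: Ozonolysis of the 1,1-disubstituted alkene to the methyl ketone; the β-ketoimide stays in the keto form and carries no other alkene, so ozone has a single site of attack.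

Step 20
Reactants: 35 hydroxy imide
Product: 36 (5R,6S)-6-acetyl-3,5-dimethyldihydro-2H-pyran-2,4(3H)-dione (C3 epimers and enol)
Conditions: DBU (1.0 equiv), CH2Cl2, 0 °C; 1 M HCl
Reagents that add atoms: none
Why: Intramolecular acyl transfer: the C16 hydroxyl attacks the imide carbonyl through a six-membered transition state and releases the auxiliary; a short reaction time at 0 °C limits enolisation of the α-acyloxy ketone at C16.

Step 21
Reactants: 26 E-alkenyl iodide; 36 lactone methyl ketone
Product: 40 tertiary allylic alcohol (C15 epimers; C18 epimers and enol), via alkenyllithium 37 (not isolated), via alkenylcerium dichloride 38 (not isolated), via lithium enolate 39 (not isolated)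
Conditions: 26, t-BuLi (2.1 equiv), Et2O, −78 °C; CeCl3, THF, −78 °C; added to 39 [36 (1.5 equiv), LiN(SiMe3)2, THF, −78 °C]; aq. NH4Cl
Reagents that add atoms: none
Why: Iodine–lithium exchange with retention of alkene geometry, transmetalation to the weakly basic organocerium, and 1,2-addition to the methyl ketone; the β-keto lactone is masked as its lithium enolate, which is neither acidic nor electrophilic. The configuration at C15 is irrelevant because this centre is ionised in step 22.

Step 22
Reactants: 40 tertiary allylic alcohol
Product: 41 shimalactone B C4-tert-butyldimethylsilyl ether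
Conditions: (+)-camphorsulfonic acid (0.2 equiv), CH2Cl2/(CF3)2CHOH 9:1, −20 → 0 °C
Reagents that add atoms: none
Why: Brønsted-acid-catalysed dehydrative allylic alkylation of a β-dicarbonyl compound: the alcohol ionises to the C13–C15 allyl cation and the enol carbon C18 attacks C15 across the lactone from a boat conformer, forming the C15–C18 bond, both quaternary centres and the oxabicycle. C16 and C20 fix the face of C18; at C15 the methyl group should take the quadrant over the ring oxygen and the planar alkenyl group the one over C20–H, and the C13=C14 bond re-forms E with both large substituents outside.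

Step 23
Reactants: 41 silyl ether
Product: 42 shimalactone B
Conditions: HF·pyridine, pyridine, THF, 0 °C → rt
Reagents that add atoms: none
Why: Fluoride cleavage of the silyl ether under buffered, non-basic conditions; no alkoxide is generated, so the non-enolisable β-keto lactone is not exposed to retro-Claisen cleavage.

## Compound list

1 | (S)-4-benzyl-3-propionyloxazolidin-2-one | CCC(=O)N1[C@@H](Cc2ccccc2)COC1=O | starting material
2 | tiglaldehyde; (E)-2-methylbut-2-enal | C/C=C(\C)C=O | starting material
3 | dibutylboron Z-enolate of 1 | C/C=C(\OB(CCCC)CCCC)N1[C@@H](Cc2ccccc2)COC1=O | intermediate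
4 | (S)-4-benzyl-3-[(2S,3S,4E)-3-hydroxy-2,4-dimethylhex-4-enoyl]oxazolidin-2-one | C/C=C(\C)[C@@H](O)[C@H](C)C(=O)N1[C@@H](Cc2ccccc2)COC1=O | intermediate
5 | (S)-4-benzyl-3-[(2S,3S,4E)-3-(tert-butyldimethylsilyloxy)-2,4-dimethylhex-4-enoyl]oxazolidin-2-one | C/C=C(\C)[C@@H](O[Si](C)(C)C(C)(C)C)[C@H](C)C(=O)N1[C@@H](Cc2ccccc2)COC1=O | intermediate
6 | lithium (2S,3S,4E)-3-(tert-butyldimethylsilyloxy)-2,4-dimethylhex-4-eneperoxoate | C/C=C(\C)[C@@H](O[Si](C)(C)C(C)(C)C)[C@H](C)C(=O)O[O-].[Li+] | intermediate
7 | (2S,3S,4E)-3-(tert-butyldimethylsilyloxy)-2,4-dimethylhex-4-enoic acid | C/C=C(\C)[C@@H](O[Si](C)(C)C(C)(C)C)[C@H](C)C(=O)O | intermediate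
8 | (2S,3S,4E)-3-(tert-butyldimethylsilyloxy)-2,4-dimethylhex-4-enoyl chloride | C/C=C(\C)[C@@H](O[Si](C)(C)C(C)(C)C)[C@H](C)C(=O)Cl | intermediate
9 | ethyl prop-1-enyl ether (E/Z mixture) | CC=COCC | starting material
10 | ketene (3R,4E)-3-(tert-butyldimethylsilyloxy)-2,4-dimethylhexa-1,4-dien-1-one | C/C=C(\C)[C@@H](O[Si](C)(C)C(C)(C)C)C(C)=C=O | intermediate
11 | (2R)-3-ethoxy-2,4-dimethyl-2-[(1R,2E)-1-(tert-butyldimethylsilyloxy)-2-methylbut-2-en-1-yl]cyclobutan-1-one (mixture at ring C3 and C4) | C/C=C(\C)[C@@H](O[Si](C)(C)C(C)(C)C)[C@@]1(C)C(OCC)C(C)C1=O | intermediate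
12 | (4R)-4-[(1R,2E)-1-(tert-butyldimethylsilyloxy)-2-methylbut-2-en-1-yl]-2,4-dimethylcyclobut-2-en-1-one | C/C=C(\C)[C@@H](O[Si](C)(C)C(C)(C)C)[C@@]1(C)C=C(C)C1=O | intermediate
13 | (E)-2-methylpent-2-enal | CC/C=C(\C)C=O | starting material
14 | (1E,3E)-2-methyl-1-(triethylsilyloxy)penta-1,3-diene | C/C=C/C(C)=C/O[Si](CC)(CC)CC | intermediate
15 | endo Diels–Alder adduct; 8-[(1R,2E)-1-(tert-butyldimethylsilyloxy)-2-methylbut-2-en-1-yl]-2,4,6,8-tetramethyl-5-(triethylsilyloxy)bicyclo[4.2.0]oct-3-en-7-one; cis-fused; H6 and C11 methyl β; C7 methyl and C10 silyloxy α (target numbering) | C/C=C(\C)[C@@H](O[Si](C)(C)C(C)(C)C)[C@@]1(C)[C@@H]2[C@H](C)C=C(C)[C@H](O[Si](CC)(CC)CC)[C@]2(C)C1=O | intermediate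
16 | C12-methylene analogue of 15 (7-methylidene bicyclo[4.2.0]oct-3-ene; both silyl ethers retained) | C/C=C(\C)[C@@H](O[Si](C)(C)C(C)(C)C)[C@@]1(C)[C@@H]2[C@H](C)C=C(C)[C@H](O[Si](CC)(CC)CC)[C@]2(C)C1=C | intermediate
17 | C10 alcohol (free allylic hydroxyl α; C4 silyl ether retained) | C/C=C(\C)[C@@H](O[Si](C)(C)C(C)(C)C)[C@@]1(C)[C@@H]2[C@H](C)C=C(C)[C@H](O)[C@]2(C)C1=C | intermediate
18 | C10 methyl carbonate of 17 | C/C=C(\C)[C@@H](O[Si](C)(C)C(C)(C)C)[C@@]1(C)[C@@H]2[C@H](C)C=C(C)[C@H](OC(=O)OC)[C@]2(C)C1=C | intermediate
19 | triene; cis-bicyclo[4.2.0]octa-2,4-diene with C12 exocyclic methylene; C5, C6, C11 as in the target | C/C=C(\C)[C@@H](O[Si](C)(C)C(C)(C)C)[C@@]1(C)[C@@H]2C(C)=CC(C)=C[C@]2(C)C1=C | intermediate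
20 | B-(C13-alkyl)-9-borabicyclo[3.3.1]nonane (C12 epimers) | C/C=C(\C)[C@@H](O[Si](C)(C)C(C)(C)C)[C@@]1(C)[C@@H]2C(C)=CC(C)=C[C@]2(C)C1CB3C4CCCC3CCC4 | intermediate
21 | C13 primary alcohol (C12 epimers) | C/C=C(\C)[C@@H](O[Si](C)(C)C(C)(C)C)[C@@]1(C)[C@@H]2C(C)=CC(C)=C[C@]2(C)C1CO | intermediate
22 | C13 aldehyde as C12-epimeric mixture | C/C=C(\C)[C@@H](O[Si](C)(C)C(C)(C)C)[C@@]1(C)[C@@H]2C(C)=CC(C)=C[C@]2(C)C1C=O | intermediate
23 | C13 aldehyde; formyl group α at C12 (cis to the C5 methyl; trans to the C4 branch) | C/C=C(\C)[C@@H](O[Si](C)(C)C(C)(C)C)[C@@]1(C)[C@@H]2C(C)=CC(C)=C[C@]2(C)[C@@H]1C=O | intermediate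
24 | terminal alkyne (ethynyl group α at C12) | C/C=C(\C)[C@@H](O[Si](C)(C)C(C)(C)C)[C@@]1(C)[C@@H]2C(C)=CC(C)=C[C@]2(C)[C@@H]1C#C | intermediate
25 | (E)-alkenyl(dimethyl)alane (C13 methyl; C14 aluminium) | C/C=C(\C)[C@@H](O[Si](C)(C)C(C)(C)C)[C@@]1(C)[C@@H]2C(C)=CC(C)=C[C@]2(C)[C@@H]1/C(C)=C/[Al](C)C | intermediate
26 | (E)-alkenyl iodide; C12-[(E)-1-iodoprop-1-en-2-yl] bicyclooctadiene | C/C=C(\C)[C@@H](O[Si](C)(C)C(C)(C)C)[C@@]1(C)[C@@H]2C(C)=CC(C)=C[C@]2(C)[C@@H]1/C(C)=C/I | intermediate
27 | (R)-4-benzyl-3-propionyloxazolidin-2-one | CCC(=O)N1[C@H](Cc2ccccc2)COC1=O | starting material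
28 | propionyl chloride | CCC(=O)Cl | starting material
29 | lithium Z-enolate of 27 | C/C=C(\O[Li])N1[C@H](Cc2ccccc2)COC1=O | intermediate
30 | (R)-4-benzyl-3-[(2S)-2-methyl-3-oxopentanoyl]oxazolidin-2-one | CCC(=O)[C@H](C)C(=O)N1[C@H](Cc2ccccc2)COC1=O | intermediate
31 | methacrolein | C=C(C)C=O | starting material
32 | dicyclohexylboron E-enolate of 30 | C/C=C(/OB(C1CCCCC1)C1CCCCC1)[C@H](C)C(=O)N1[C@H](Cc2ccccc2)COC1=O | intermediate
33 | (R)-4-benzyl-3-[(2S,4R,5S)-5-hydroxy-2,4,6-trimethyl-3-oxohept-6-enoyl]oxazolidin-2-one | C=C(C)[C@@H](O)[C@@H](C)C(=O)[C@H](C)C(=O)N1[C@H](Cc2ccccc2)COC1=O | intermediate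
34 | secondary ozonide (1,2,4-trioxolane) of 33 | CC1(OCOO1)[C@@H](O)[C@@H](C)C(=O)[C@H](C)C(=O)N1[C@H](Cc2ccccc2)COC1=O | intermediate
35 | (R)-4-benzyl-3-[(2S,4R,5S)-5-hydroxy-2,4-dimethyl-3,6-dioxoheptanoyl]oxazolidin-2-one | CC(=O)[C@@H](O)[C@@H](C)C(=O)[C@H](C)C(=O)N1[C@H](Cc2ccccc2)COC1=O | intermediate
36 | (5R,6S)-6-acetyl-3,5-dimethyldihydro-2H-pyran-2,4(3H)-dione (C3 epimers and enol) | CC(=O)[C@H]1OC(=O)C(C)C(=O)[C@@H]1C | intermediate
37 | (E)-alkenyllithium from 26 | C/C=C(\C)[C@@H](O[Si](C)(C)C(C)(C)C)[C@@]1(C)[C@@H]2C(C)=CC(C)=C[C@]2(C)[C@@H]1/C(C)=C/[Li] | intermediate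
38 | (E)-alkenylcerium dichloride | C/C=C(\C)[C@@H](O[Si](C)(C)C(C)(C)C)[C@@]1(C)[C@@H]2C(C)=CC(C)=C[C@]2(C)[C@@H]1/C(C)=C/[Ce](Cl)Cl | intermediate
39 | lithium enolate of 36 | CC(=O)[C@H]1OC(=O)C(C)=C(O[Li])[C@@H]1C | intermediate
40 | tertiary allylic alcohol; C15 carbinol bearing the β-keto-δ-lactone at C16 (C15 and C18 epimers) | C/C=C(\C)[C@@H](O[Si](C)(C)C(C)(C)C)[C@@]1(C)[C@@H]2C(C)=CC(C)=C[C@]2(C)[C@@H]1/C(C)=C/C(C)(O)[C@H]1OC(=O)C(C)C(=O)[C@@H]1C | intermediate
41 | shimalactone B C4-tert-butyldimethylsilyl ether | C/C=C(\C)[C@@H](O[Si](C)(C)C(C)(C)C)[C@@]1(C)[C@@H]2C(C)=CC(C)=C[C@]2(C)[C@@H]1/C(C)=C/[C@]1(C)[C@H]2OC(=O)[C@]1(C)C(=O)[C@@H]2C | intermediate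
42 | shimalactone B | C/C=C(\C)[C@@H](O)[C@@]1(C)[C@@H]2C(C)=CC(C)=C[C@]2(C)[C@@H]1/C(C)=C/[C@]1(C)[C@H]2OC(=O)[C@]1(C)C(=O)[C@@H]2C | target

## Step count and uncertain steps

Total: 23 steps. Longest linear sequence: 18 steps (steps 1–6, 8–16, 21–23). Step 7 and steps 17–20 are side branches.

**Step 8 (key step).** The cycloaddition may be slow, because the nucleophilic diene terminus must bond to C6 next to quaternary C5 and the dienophile carries an α-methyl group. Forcing may cause electrocyclic opening of 12 to a vinylketene, Lewis-acid-induced conjugate addition without ring closure, or erosion of regiocontrol by the two methyl groups of the diene. The fallback sets out from 12 and 13 and comes back at 19. Enal 13 is condensed with morpholine to 4-[(1E,3E)-2-methylpenta-1,3-dien-1-yl]morpholine F1, a far more nucleophilic 1-aminodiene. It should add to 12 at or below room temperature without Lewis acid, in the same regio- and facial sense, to give the C10 morpholino adduct F2. Wittig methylenation as in step 9 gives the methylene amine F3, and N-methylation with MeI gives the allylic ammonium iodide F4. Ionisation and β-hydride loss with Pd(PPh3)4 and Et3N in THF, as in step 12, then lead to 19.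

**Step 5.** Ring closure may occur on the other face of the ketene, because 1,2-induction from an acyclic silyloxy stereocentre in a ketene cycloaddition is hard to predict; this would give the C5 epimer. The fallback sets out from 8 and comes back at 12. Ketene 10 is combined with ethyl prop-1-ynyl ether to give the 3-ethoxycyclobutenone F5. 1,2-Reduction with i-Bu2AlH gives the cyclobutenol F6, and dilute acid hydrolyses the enol ether with loss of water to give 12. The carbonyl group then ends up on the carbon delivered by the alkyne. The same facial preference of the ketene therefore gives the opposite C4/C5 relationship, so the two ketenophiles are stereochemically complementary.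

**Step 6.** Loss of ethoxide may be slow or reversible, because ethoxide is a poor leaving group and the strained enone invites conjugate re-addition. The fallback sets out from 8 and comes back at 12. Ketene 10 is trapped with phenyl prop-1-enyl sulfide to give the 3-(phenylthio)cyclobutanone F7. NaIO4 oxidises sulfur selectively to the sulfoxide F8, and Et3N at room temperature expels the sulfenate, a much better and non-returning leaving group, to give 12.

**Step 12.** Ionisation at C10 may be slow, because this carbon is flanked by quaternary C11. At the temperature then needed, thermal six-electron ring opening of the product diene to a cyclooctatriene and re-closure could erode the ring-fusion configuration. The fallback sets out from 17 and comes back at 19. Dess–Martin oxidation of 17 gives the C10 enone F9. KN(SiMe3)2 and PhNTf2 at −78 °C deprotonate C7, the only available position, and give the cyclohexadienyl triflate F10. Reduction with Pd(PPh3)4, Bu3SnH and LiCl in THF at room temperature gives 19.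

**Step 22.** Several processes may compete under the acid: protonation of the ring diene; loss of the C4 silyl ether followed by ionisation of the allylic alcohol; loss of a proton from the allyl cation to a triene; ring expansion of the cyclobutane through the C13 terminus of the allyl cation, which adjoins C12; or closure on the wrong face of C15, where the two quadrants differ only modestly in size. The fallback sets out from 40 and comes back at 41. Silylation with TMSOTf and Et3N gives the bis(trimethylsilyl) derivative F11, a tertiary allylic silyl ether that also carries the silyl enol ether of the β-keto lactone. Catalytic TMSOTf in CH2Cl2 at −78 °C ionises the allylic silyl ether, and the silyl enol ether, a much better nucleophile than the enol, closes onto C15 in a Mukaiyama-type intramolecular alkylation. These conditions are aprotic and cold, should spare the diene and the C4 ether, and shorten the lifetime of the cation. They do not change the facial question at C15, so if that is the failure, the C15 epimers would have to be separated.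

## Further compounds

F1 | step 8 | 4-[(1E,3E)-2-methylpenta-1,3-dien-1-yl]morpholine | C/C=C/C(C)=C/N1CCOCC1
F2 | step 8 | C10 morpholino Diels–Alder adduct (analogue of 15) | C/C=C(\C)[C@@H](O[Si](C)(C)C(C)(C)C)[C@@]1(C)[C@@H]2[C@H](C)C=C(C)[C@H](N3CCOCC3)[C@]2(C)C1=O
F3 | step 8 | C12-methylene C10 morpholino compound | C/C=C(\C)[C@@H](O[Si](C)(C)C(C)(C)C)[C@@]1(C)[C@@H]2[C@H](C)C=C(C)[C@H](N3CCOCC3)[C@]2(C)C1=C
F4 | step 8 | allylic N-methylmorpholinium iodide | C/C=C(\C)[C@@H](O[Si](C)(C)C(C)(C)C)[C@@]1(C)[C@@H]2[C@H](C)C=C(C)[C@H]([N+]3(C)CCOCC3)[C@]2(C)C1=C.[I-]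
F5 | step 5 | (4R)-3-ethoxy-2,4-dimethyl-4-[(1R,2E)-1-(tert-butyldimethylsilyloxy)-2-methylbut-2-en-1-yl]cyclobut-2-en-1-one | C/C=C(\C)[C@@H](O[Si](C)(C)C(C)(C)C)[C@@]1(C)C(=O)C(C)=C1OCC
F6 | step 5 | 3-ethoxycyclobut-2-en-1-ol from F5 | C/C=C(\C)[C@@H](O[Si](C)(C)C(C)(C)C)[C@@]1(C)C(O)C(C)=C1OCC
F7 | step 6 | 3-(phenylthio)cyclobutanone analogue of 11 | C/C=C(\C)[C@@H](O[Si](C)(C)C(C)(C)C)[C@@]1(C)C(Sc2ccccc2)C(C)C1=O
F8 | step 6 | 3-(phenylsulfinyl)cyclobutanone | C/C=C(\C)[C@@H](O[Si](C)(C)C(C)(C)C)[C@@]1(C)C(S(=O)c2ccccc2)C(C)C1=O
F9 | step 12 | C10 enone (C8=C9–C10=O) with C12 methylene | C/C=C(\C)[C@@H](O[Si](C)(C)C(C)(C)C)[C@@]1(C)[C@@H]2[C@H](C)C=C(C)C(=O)[C@]2(C)C1=C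
F10 | step 12 | C10 cyclohexadienyl triflate | C/C=C(\C)[C@@H](O[Si](C)(C)C(C)(C)C)[C@@]1(C)[C@@H]2C(C)=CC(C)=C(OS(=O)(=O)C(F)(F)F)[C@]2(C)C1=C
F11 | step 22 | bis(trimethylsilyl) derivative of 40 (C15 silyl ether; C19 silyl enol ether) | C/C=C(\C)[C@@H](O[Si](C)(C)C(C)(C)C)[C@@]1(C)[C@@H]2C(C)=CC(C)=C[C@]2(C)[C@@H]1/C(C)=C/C(C)(O[Si](C)(C)C)[C@H]1OC(=O)C(C)=C(O[Si](C)(C)C)[C@@H]1C
A1 | alternative 1 | dimethyl mesaconate | COC(=O)/C=C(\C)C(=O)OC
A2 | alternative 1 | mesitylene | Cc1cc(C)cc(C)c1
A3 | alternative 1 | bicyclo[4.2.0]octa-2,4-diene diester | COC(=O)[C@@]1(C)[C@@H]2C(C)=CC(C)=C[C@]2(C)[C@@H]1C(=O)OC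
A4 | alternative 2 | butyrolactone 2-diazopropanoyl benzyl ester | O=C(OCc1ccccc1)[C@]1(C)COC(=O)[C@]1(C)C(=O)C(C)=[N+]=[N-]
A5 | alternative 2 | 2-oxabicyclo[2.2.1]heptane-3,5-dione benzyl ester | O=C(OCc1ccccc1)[C@]1(C)[C@H]2OC(=O)[C@]1(C)C(=O)[C@@H]2C
A6 | alternative 3 | ketene with Z-alkene and ketal | CC(C)(C)[Si](C)(C)OC/C(C)=C\[C@@H](C)C1(OCCO1)C(C)=C=O
A7 | alternative 3 | bicyclo[2.1.1]hexan-5-one ketal | CC(C)(C)[Si](C)(C)OC[C@]1(C)[C@H]2C(=O)[C@]1(C)C3(OCCO3)[C@@H]2C
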